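The route rests on disconnecting the C4a–C5 bond of the 2H-chromen-6(5H)-one core, the link between the sp2 carbon shared by the pyran and carbocyclic rings and the quaternary C5 that carries methyl and prenyl. It is forged by an enantioselective intramolecular reductive Heck reaction: the alkenyl iodide of a 5-iodo-2H-pyran, tethered through a 1,3-diketone to a 2-prenyl enone, adds 6-exo to the internal alkene carbon, and formate turns the exocyclic methylene into the C5 methyl. One operation closes the carbocycle, sets the only stereocentre and delivers the cross-conjugated dienone. The precursor is a monocyclic iodopyranyl ene-1,3-dione made by crossed Claisen condensation, and C7 acylation finishes the synthesis.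

Key step: step 6

Remark: 9 and 12 are drawn as their C8-enol tautomers, 1 is taken as the purchasable repellent butopyronoxyl, and tBu-PHOX means whichever enantiomer gives (5S)-9, with the first cyclisation showing the sense of induction.

Step 1
Reactants: 1 butopyronoxyl (butyl 2,2-dimethyl-4-oxo-3,4-dihydro-2H-pyran-6-carboxylate)
Product: 2 butyl 5-iodo-2,2-dimethyl-4-oxo-3,4-dihydro-2H-pyran-6-carboxylate
Conditions: ICl, pyridine, CH2Cl2, 0 °C → rt
Reagents that add atoms: iodine monochloride, ClI
Why: Electrophilic α-iodination of a β-alkoxy enone: the enol-ether carbon C5 is the nucleophilic site and pyridine removes the proton, which restores the vinylogous ester with iodine on C5.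

Step 2
Reactants: 2 butyl 5-iodo-2,2-dimethyl-4-oxo-3,4-dihydro-2H-pyran-6-carboxylate
Product: 3 butyl 4-hydroxy-5-iodo-2,2-dimethyl-3,4-dihydro-2H-pyran-6-carboxylate (racemic)
Conditions: NaBH4, CeCl3·7H2O, MeOH, −20 °C
Reagents that add atoms: none
Why: Luche reduction should deliver hydride 1,2 to the enone carbonyl only, leaving the ester and the C–I bond; the new carbinol centre is racemic and is removed in step 3.

Step 3
Reactants: 3 butyl 4-hydroxy-5-iodo-2,2-dimethyl-3,4-dihydro-2H-pyran-6-carboxylate
Product: 5 butyl 5-iodo-2,2-dimethyl-2H-pyran-6-carboxylate, via allylic mesylate 4 (not isolated)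
Conditions: MsCl, Et3N, CH2Cl2, 0 °C; then DBU, rt
Reagents that add atoms: none
Why: Mesylation and base-promoted 1,2-elimination (the dehydration that turns chroman-4-ols into 2H-chromenes): the allylic, oxygen-stabilised mesylate should lose methanesulfonate toward the C3 methylene to give the conjugated 2H-pyran diene.

Step 4
Reactants: 6 sulcatone (6-methylhept-5-en-2-one)
Product: 7 6-methyl-3-methylidenehept-5-en-2-one
Conditions: (CH2O)n, N-methylanilinium trifluoroacetate, THF, reflux
Reagents that add atoms: paraformaldehyde (as formaldehyde), C=O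
Why: Direct Mannich-type α-methylenation proceeds through the more substituted, thermodynamic enol of the methyl ketone, so C3 and not the methyl group should be methylenated.

Step 5
Reactants: 5 butyl 5-iodo-2,2-dimethyl-2H-pyran-6-carboxylate; 7 6-methyl-3-methylidenehept-5-en-2-one
Product: 8 1-(5-iodo-2,2-dimethyl-2H-pyran-6-yl)-7-methyl-4-methylideneoct-6-ene-1,3-dione
Conditions: 7 (2.2 equiv), LiN(iPr)2 (2.2 equiv), THF, −78 °C; then 5, −78 → −30 °C; AcOH quench
Reagents that add atoms: none
Why: Crossed Claisen condensation: the kinetic methyl-side lithium enolate of enone 7 acylates the non-enolisable ester 5, and the second equivalent of enolate deprotonates the 1,3-diketone, which drives the reaction and holds the product as its chelated lithium enolate until the quench.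

Step 6
Reactants: 8 1-(5-iodo-2,2-dimethyl-2H-pyran-6-yl)-7-methyl-4-methylideneoct-6-ene-1,3-dione
Product: 9 (5S)-8-hydroxy-2,2,5-trimethyl-5-(3-methylbut-2-en-1-yl)-2H-chromen-6(5H)-one
Conditions: Pd2(dba)3 (5 mol %), tBu-PHOX (12 mol %, handedness selected for 5S), HCO2Na (2 equiv), DMF, 70 °C
Reagents that add atoms: none
Why: Oxidative addition of the zerovalent palladium–PHOX complex into the C–I bond at C5 of the pyran gives an alkenylpalladium iodide that carbopalladates the 1,1-disubstituted enone alkene at its internal carbon; the resulting neopentyl-type alkylpalladium has no β-hydrogen, so formate exchange, loss of CO2 and C–H reductive elimination turn the former methylene into the C5 methyl. The closest known reaction type is the enantioselective intramolecular reductive Heck cyclisation of aryl and alkenyl iodides onto tethered 2-substituted acryloyl units, which gives quaternary oxindoles, isoquinolinediones and tetrahydropyridines. The carbocycle closes in the 6-exo-trig mode through a tether that is the carbon analogue of an N-acyl methacrylamide. C5 is created in the migratory insertion, and the alkene face that binds cis to the alkenyl group is chosen by the chiral P,N ligand, the only control element. The step needs insertion to outrun formate reduction of the alkenylpalladium and 7-endo closure; the six-membered exo transition state, the activated β-iodo enone carbon and the absence of β-hydrogen after insertion should secure this, and the weakly basic formate leaves the enolised diketone neutral so that it cyclises through its diketo tautomer.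

Step 7
Reactants: 9 (5S)-8-hydroxy-2,2,5-trimethyl-5-(3-methylbut-2-en-1-yl)-2H-chromen-6(5H)-one; 10 3-phenylpropanoic acid
Product: 12 (5S)-8-hydroxy-2,2,5-trimethyl-5-(3-methylbut-2-en-1-yl)-7-(3-phenylpropanoyl)-2H-chromen-6(5H)-one, via enol ester 11 (not isolated)
Conditions: DCC, DMAP (1.2 equiv), CH2Cl2, rt
Reagents that add atoms: none
Why: Steglich esterification of the vinylogous acid gives an enol ester that DMAP should convert by O-to-C acyl transfer (the standard C-acylation of cyclohexane-1,3-diones) into the hydrogen-bonded 7-acyl enol, while the quaternary C5 cannot epimerise.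

Compound list
1 | butopyronoxyl, butyl 2,2-dimethyl-4-oxo-3,4-dihydro-2H-pyran-6-carboxylate | CCCCOC(=O)C1=CC(=O)CC(C)(C)O1 | starting material
2 | butyl 5-iodo-2,2-dimethyl-4-oxo-3,4-dihydro-2H-pyran-6-carboxylate | CCCCOC(=O)C1=C(I)C(=O)CC(C)(C)O1 | intermediate
3 | butyl 4-hydroxy-5-iodo-2,2-dimethyl-3,4-dihydro-2H-pyran-6-carboxylate (racemic) | CCCCOC(=O)C1=C(I)C(O)CC(C)(C)O1 | intermediate
4 | butyl 5-iodo-2,2-dimethyl-4-(methylsulfonyloxy)-3,4-dihydro-2H-pyran-6-carboxylate (not isolated) | CCCCOC(=O)C1=C(I)C(OS(C)(=O)=O)CC(C)(C)O1 | intermediate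
5 | butyl 5-iodo-2,2-dimethyl-2H-pyran-6-carboxylate | CCCCOC(=O)C1=C(I)C=CC(C)(C)O1 | intermediate
6 | sulcatone, 6-methylhept-5-en-2-one | CC(=O)CCC=C(C)C | starting material
7 | 6-methyl-3-methylidenehept-5-en-2-one | CC(=O)C(=C)CC=C(C)C | intermediate
8 | 1-(5-iodo-2,2-dimethyl-2H-pyran-6-yl)-7-methyl-4-methylideneoct-6-ene-1,3-dione | CC(C)=CCC(=C)C(=O)CC(=O)C1=C(I)C=CC(C)(C)O1 | intermediate
9 | (5S)-8-hydroxy-2,2,5-trimethyl-5-(3-methylbut-2-en-1-yl)-2H-chromen-6(5H)-one | CC(C)=CC[C@]1(C)C(=O)C=C(O)C2=C1C=CC(C)(C)O2 | intermediate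
10 | 3-phenylpropanoic acid | OC(=O)CCc1ccccc1 | starting material
11 | (5S)-2,2,5-trimethyl-5-(3-methylbut-2-en-1-yl)-6-oxo-5,6-dihydro-2H-chromen-8-yl 3-phenylpropanoate (not isolated) | CC(C)=CC[C@]1(C)C(=O)C=C(OC(=O)CCc3ccccc3)C2=C1C=CC(C)(C)O2 | intermediate
12 | (5S)-8-hydroxy-2,2,5-trimethyl-5-(3-methylbut-2-en-1-yl)-7-(3-phenylpropanoyl)-2H-chromen-6(5H)-one | CC(C)=CC[C@]1(C)C(=O)C(C(=O)CCc2ccccc2)=C(O)C2=C1C=CC(C)(C)O2 | target

Total step count: 7. Longest linear sequence: 6 steps (1, 2, 3, 5, 6, 7, from 1 to 12).

Steps most likely to fail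

Step 6 (key step). What may go wrong: formate may reduce the alkenylpalladium iodide before insertion, the enone may suffer conjugate reduction, the enolised diketone may sequester the catalyst, and facial selectivity on the flexible tether may be poor. The fallback is a classical asymmetric Heck reaction ending in β-hydride elimination, with no hydride source; it sets out from 5 and comes back at 9. Wittig olefination of (tert-butyldimethylsilyloxy)acetaldehyde with 3-(triphenylphosphoranylidene)butan-2-one gives (E)-5-(tert-butyldimethylsilyloxy)-3-methylpent-3-en-2-one F1. Its kinetic lithium enolate is condensed with 5 as in step 5 to give (E)-6-(tert-butyldimethylsilyloxy)-1-(5-iodo-2,2-dimethyl-2H-pyran-6-yl)-4-methylhex-4-ene-1,3-dione F2. Pd2(dba)3, (R)-BINAP and Ag3PO4 in DMA at 80 °C should close the ring 6-exo at the methyl-bearing alkene carbon, and β-hydride elimination toward the CH2OSi group gives the silyl enol ether (5S)-5-[2-(tert-butyldimethylsilyloxy)ethenyl]-8-hydroxy-2,2,5-trimethyl-2H-chromen-6(5H)-one F3; the E-alkene and the BINAP antipode together fix C5. Aqueous acetic acid gives 2-[(5S)-8-hydroxy-2,2,5-trimethyl-6-oxo-5,6-dihydro-2H-chromen-5-yl]acetaldehyde F4. Wittig reaction with excess isopropylidenetriphenylphosphorane (to cover the acidic dione) installs the prenyl group and gives 9.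

Step 5. What may go wrong: the cross-conjugated enolate of 7 may undergo anionic Michael oligomerisation or γ-deprotonation, and the diketonate may cyclise through oxygen onto the iodo-diene or the methylene enone. The fallback installs the methylene after the Claisen condensation; it sets out from 5 and 6 and comes back at 8. The kinetic enolate of sulcatone 6 (LiN(iPr)2, THF, −78 °C) is acylated with 5 to give the saturated diketone 1-(5-iodo-2,2-dimethyl-2H-pyran-6-yl)-7-methyloct-6-ene-1,3-dione F5. Its dianion (LiN(iPr)2, 2.2 equiv) is aminomethylated at the only γ-CH2 with dimethylmethyleneiminium iodide to give the Mannich base 4-[(dimethylamino)methyl]-1-(5-iodo-2,2-dimethyl-2H-pyran-6-yl)-7-methyloct-6-ene-1,3-dione F6. MeI gives the trimethylammonium iodide F7, and NaHCO3 induces β-elimination of trimethylamine to give 8.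

Step 1. What may go wrong: electrophilic iodination may be sluggish or unselective, because the enol-ether carbon is deactivated by both the ketone and the ester. The fallback is addition–elimination bromination followed by halogen exchange; it sets out from 1 and comes back at 2. Br2 in CH2Cl2 at 0 °C adds across the enol-ether double bond to give butyl 5,6-dibromo-2,2-dimethyl-4-oxotetrahydro-2H-pyran-6-carboxylate F8 (not isolated). Et3N eliminates HBr to give butyl 5-bromo-2,2-dimethyl-4-oxo-3,4-dihydro-2H-pyran-6-carboxylate F9. Copper-catalysed halogen exchange (CuI, NaI, trans-N,N'-dimethylcyclohexane-1,2-diamine, dioxane, 110 °C) gives 2.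

Further compounds
F1 | step 6 | (E)-5-(tert-butyldimethylsilyloxy)-3-methylpent-3-en-2-one | CC(=O)/C(C)=C/CO[Si](C)(C)C(C)(C)C
F2 | step 6 | (E)-6-(tert-butyldimethylsilyloxy)-1-(5-iodo-2,2-dimethyl-2H-pyran-6-yl)-4-methylhex-4-ene-1,3-dione | O=C(CC(=O)C1=C(I)C=CC(C)(C)O1)/C(C)=C/CO[Si](C)(C)C(C)(C)C
F3 | step 6 | (5S)-5-[2-(tert-butyldimethylsilyloxy)ethenyl]-8-hydroxy-2,2,5-trimethyl-2H-chromen-6(5H)-one | CC(C)(C)[Si](C)(C)OC=C[C@]1(C)C(=O)C=C(O)C2=C1C=CC(C)(C)O2
F4 | step 6 | 2-[(5S)-8-hydroxy-2,2,5-trimethyl-6-oxo-5,6-dihydro-2H-chromen-5-yl]acetaldehyde | O=CC[C@]1(C)C(=O)C=C(O)C2=C1C=CC(C)(C)O2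
F5 | step 5 | 1-(5-iodo-2,2-dimethyl-2H-pyran-6-yl)-7-methyloct-6-ene-1,3-dione | CC(C)=CCCC(=O)CC(=O)C1=C(I)C=CC(C)(C)O1
F6 | step 5 | 4-[(dimethylamino)methyl]-1-(5-iodo-2,2-dimethyl-2H-pyran-6-yl)-7-methyloct-6-ene-1,3-dione | CC(C)=CCC(CN(C)C)C(=O)CC(=O)C1=C(I)C=CC(C)(C)O1
F7 | step 5 | {2-[3-(5-iodo-2,2-dimethyl-2H-pyran-6-yl)-3-oxopropanoyl]-5-methylhex-4-en-1-yl}trimethylammonium iodide | CC(C)=CCC(C[N+](C)(C)C)C(=O)CC(=O)C1=C(I)C=CC(C)(C)O1.[I-]
F8 | step 1 | butyl 5,6-dibromo-2,2-dimethyl-4-oxotetrahydro-2H-pyran-6-carboxylate | CCCCOC(=O)C1(Br)C(Br)C(=O)CC(C)(C)O1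
F9 | step 1 | butyl 5-bromo-2,2-dimethyl-4-oxo-3,4-dihydro-2H-pyran-6-carboxylate | CCCCOC(=O)C1=C(Br)C(=O)CC(C)(C)O1
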